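**Strategy.** Ring G carries oxygen on five contiguous carbons (C1 ring F oxygen, C6 ring H oxygen, C3–C5 hydroxyls) and hydrogen only on C2; rings C and E repeat this pattern. Each such ring is disconnected into a squarate-derived 2-aryloxy-3,4-dimethoxycyclobutenone (four carbons with their oxygens, inner aryl ether included) and an aryl ethynyl ether (C1, C2 and the outer aryl ether). In the key step, heating cyclobutenone 7 with ring F ynol ether 18 forms the C2–C3 and C1–C6 bonds and closes ring G in one operation, so no aryl–oxygen bond of ring G is made by coupling. The same annulation later closes rings C and E; only the A–B ether comes from an Ullmann coupling.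

Key step: step 12

**Remarks on the chemistry**
- Rings are lettered A to H from the 2,4,6-trihydroxyphenyl end to the 3,4,5-trihydroxyphenyl end. Ring G: C1 (ring F oxygen), C2 (H), C3–C5 (OH), C6 (ring H oxygen). Ring E: C1 (ring D oxygen), C2 (ring F oxygen), C3 (H), C4–C6 (OH). Ring C: C1 (ring B oxygen), C2 (H), C3–C5 (OH), C6 (ring D oxygen).
- The target has no stereocentre. Cyclobutenones 6, 7, 43, 44, 53 and 54 are racemates and are written without a stereodescriptor (7 is O=C1C(Oc2cc(OC)c(OC)c(OC)c2)=C(OC)C1OC); a wedge at C4 would wrongly imply a single enantiomer, and the centre vanishes on aromatisation.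
- Assumption: 2,4,6-trimethoxyphenol 30, 4-bromo-2,6-dimethoxybenzaldehyde 31 and 4-(benzyloxy)-3,5-dimethoxybenzaldehyde 39 are taken as catalogue compounds.
- Dichloroacetylene is never handled as a substance. In steps 10, 15 and 19 it is a reagent made from trichloroethylene 14 by K2CO3 in DMF and consumed in the same flask by the phenoxide; these steps are run under nitrogen and quenched with water before any concentration.
- Aryl abbreviations used in names:
  - ArH = 3,4,5-trimethoxyphenyl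
  - ArF = 5-(benzyloxy)-2,3-dimethoxyphenyl
  - ArFGH = 3,4-dimethoxy-5-[3,4,5-trimethoxy-2-(3,4,5-trimethoxyphenoxy)phenoxy]phenyl
  - ArAB = 2,6-dimethoxy-4-(2,4,6-trimethoxyphenoxy)phenyl
  - ArD = 4-(benzyloxy)-3,5-dimethoxyphenyl
  - ArABCD = 4-{6-[2,6-dimethoxy-4-(2,4,6-trimethoxyphenoxy)phenoxy]-2,3,4-trimethoxyphenoxy}-2,6-dimethoxyphenyl

## Route

**Methyl squaryl chloride and the ring H cyclobutenone**

Step 1
Reactants: 1 dimethyl squarate
Product: 2 3-hydroxy-4-methoxycyclobut-3-ene-1,2-dione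
Conditions: NaOH (1.0 equiv), THF–H2O, 0 °C to rt; then HCl (1.0 equiv), evaporate, extract into acetone
Reagents that add atoms: sodium hydroxide, [Na+].[OH-]
Why: Hydroxide adds to a methoxy-bearing ring carbon and expels methoxide (saponification of a vinylogous ester by addition–elimination), and the delocalised squarate monoanion that results resists a second attack, so the half-ester should be obtained.

Step 2
Reactants: 2 3-hydroxy-4-methoxycyclobut-3-ene-1,2-dione
Product: 3 3-chloro-4-methoxycyclobut-3-ene-1,2-dione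
Conditions: (COCl)2 (1.2 equiv), DMF (cat.), CH2Cl2, 0 °C to rt
Reagents that add atoms: oxalyl chloride, O=C(Cl)C(=O)Cl
Why: The vinylogous carboxylic acid is converted into its chloride by the chloroiminium (Vilsmeier) reagent from oxalyl chloride and DMF, as in a standard acid chloride formation.

Step 3
Reactants: 3 3-chloro-4-methoxycyclobut-3-ene-1,2-dione; 4 3,4,5-trimethoxyphenol
Product: 5 3-methoxy-4-(3,4,5-trimethoxyphenoxy)cyclobut-3-ene-1,2-dione
Conditions: i-Pr2NEt (1.1 equiv), CH2Cl2, −78 to 0 °C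
Reagents that add atoms: none
Why: Acylation-type addition–elimination of the phenol oxygen at the chlorine-bearing carbon of the vinylogous acid chloride should give the mixed squarate, since chloride leaves far more readily than methoxide and the hindered amine only removes HCl.

Step 4
Reactants: 5 3-methoxy-4-(3,4,5-trimethoxyphenoxy)cyclobut-3-ene-1,2-dione
Product: 6 racemic 4-hydroxy-3-methoxy-2-(3,4,5-trimethoxyphenoxy)cyclobut-2-en-1-one
Conditions: LiAlH(OtBu)3 (1.05 equiv), THF, −78 °C; then H2O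
Reagents that add atoms: none
Why: Carbonyl 1,2-reduction with the bulky alkoxyaluminium hydride, the reagent used for dialkyl squarates, should select the carbonyl next to the methoxy-bearing carbon because it is the vinylogous ester of the weaker aryloxy donor and the less shielded one; the new C4 stereocentre forms as a racemate and is erased in step 12.

Step 5
Reactants: 6 racemic 4-hydroxy-3-methoxy-2-(3,4,5-trimethoxyphenoxy)cyclobut-2-en-1-one
Product: 7 racemic 3,4-dimethoxy-2-(3,4,5-trimethoxyphenoxy)cyclobut-2-en-1-one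
Conditions: MeI (10 equiv), Ag2O (2 equiv), CaSO4, MeCN, rt, dark
Reagents that add atoms: iodomethane, CI
Why: Purdie methylation (MeI with Ag2O) etherifies the secondary alcohol without strong base, so the base-labile hydroxycyclobutenone should survive; the racemic C4 centre is unchanged.

**Ring F ynol ether**

Step 6
Reactants: 8 3-hydroxy-4,5-dimethoxybenzaldehyde
Product: 9 3,4-dimethoxy-5-(methoxymethoxy)benzaldehyde
Conditions: MOMCl (1.3 equiv), i-Pr2NEt, CH2Cl2, 0 °C to rt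
Reagents that add atoms: chloromethyl methyl ether, COCCl
Why: Alkylation of the phenol with MOMCl (acetal protection) masks the oxygen that will later carry the alkyne and tolerates the aldehyde.

Step 7
Reactants: 9 3,4-dimethoxy-5-(methoxymethoxy)benzaldehyde
Product: 11 3,4-dimethoxy-5-(methoxymethoxy)phenol, via aryl formate 10 (not isolated)
Conditions: mCPBA (1.2 equiv), CH2Cl2, 0 °C to rt; aq. Na2SO3/NaHCO3 wash; then K2CO3 (cat.), MeOH, rt
Reagents that add atoms: meta-chloroperbenzoic acid, OOC(=O)c1cccc(Cl)c1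
Why: Baeyer–Villiger oxidation of the electron-rich benzaldehyde proceeds with aryl migration (Dakin-type outcome), and mild methanolysis of the formate frees the phenol at C1 of ring F while the MOM ether stays.

Step 8
Reactants: 11 3,4-dimethoxy-5-(methoxymethoxy)phenol
Product: 12 5-(benzyloxy)-1,2-dimethoxy-3-(methoxymethoxy)benzene
Conditions: BnBr (1.2 equiv), K2CO3, DMF, rt
Reagents that add atoms: benzyl bromide, BrCc1ccccc1
Why: Williamson etherification installs a benzyl group that survives n-BuLi at low temperature and heat and is removed later by hydrogenolysis.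

Step 9
Reactants: 12 5-(benzyloxy)-1,2-dimethoxy-3-(methoxymethoxy)benzene
Product: 13 5-(benzyloxy)-2,3-dimethoxyphenol
Conditions: HCl (conc., cat.), MeOH, 50 °C
Reagents that add atoms: none
Why: Acid-catalysed acetal exchange with methanol removes the MOM group only, since benzyl and methyl aryl ethers are inert to dilute acid.

Step 10
Reactants: 13 5-(benzyloxy)-2,3-dimethoxyphenol; 14 trichloroethylene
Product: 15 5-(benzyloxy)-1-{[(E)-1,2-dichloroethenyl]oxy}-2,3-dimethoxybenzene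
Conditions: trichloroethylene (2 equiv), K2CO3 (3 equiv), DMF, 70 °C, N2
Reagents that add atoms: none
Why: Carbonate dehydrochlorinates trichloroethylene to dichloroacetylene, which is consumed as it forms by anti addition of the phenoxide (nucleophilic addition to a haloalkyne), and this should give the (E)-1,2-dichlorovinyl ether.

Step 11
Reactants: 15 5-(benzyloxy)-1-{[(E)-1,2-dichloroethenyl]oxy}-2,3-dimethoxybenzene
Product: 18 1-(benzyloxy)-3-(ethynyloxy)-4,5-dimethoxybenzene, via chloroethynyl ether 16 (not isolated), via lithium acetylide 17 (not isolated)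
Conditions: n-BuLi (2.5 equiv), THF, −78 to −40 °C; then H2O, −78 °C
Reagents that add atoms: none
Why: The known conversion of 1,2-dichlorovinyl ethers into ynol ethers should apply: n-BuLi eliminates HCl, a second equivalent effects lithium–chlorine exchange on the chloroalkyne, and water protonates the acetylide, all below the temperature of ortho-lithiation or benzyl ether rearrangement.

**Key benzannulation and the FGH ynol ether**

Step 12
Reactants: 7 racemic 3,4-dimethoxy-2-(3,4,5-trimethoxyphenoxy)cyclobut-2-en-1-one; 18 1-(benzyloxy)-3-(ethynyloxy)-4,5-dimethoxybenzene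
Product: 23 5-[5-(benzyloxy)-2,3-dimethoxyphenoxy]-2,3-dimethoxy-4-(3,4,5-trimethoxyphenoxy)phenol, via vinylketene 19 (not isolated), via vinylcyclobutenone 20 (not isolated), via dienylketene 21 (not isolated), via cyclohexadienone 22 (not isolated)
Conditions: 7 (1.5 equiv), 18 (1.0 equiv), toluene (0.2 M), argon, 80 °C then 110 °C; then KOH, MeOH, rt (cleaves any aryl ester formed from 23 and excess ketene)
Reagents that add atoms: none
Why: Thermal 4π-electrocyclic opening of 7, with the C4 methoxy group rotating outward, gives vinylketene 19, whose ketene C=C bond adds the electron-rich alkyne of 18 in a [2+2] cycloaddition to give vinylcyclobutenone 20; a second 4π opening gives dienylketene 21, 6π-electrocyclisation gives cyclohexadienone 22, and enolisation gives phenol 23. The closest known reaction type is the Danheiser benzannulation of cyclobutenones with alkoxyacetylenes. Ring G is closed by the thermal disrotatory 6π-electrocyclisation of 21, which re-forms the C3–C4 bond after the cycloaddition has made the C2–C3 and C1–C6 bonds. No stereocentre is created in 23, and the racemic centres of 7, 20 and 22 are destroyed on aromatisation. The step needs one regiochemical outcome in the ketene–alkyne cycloaddition, and the polarisation of the ynol ether secures it: the unsubstituted, nucleophilic alkyne carbon bonds to the electrophilic ketene carbonyl carbon, so the ring F oxygen ends on C1, meta to the new C3 hydroxyl and next to the ring H oxygen on C6. Outward rotation of the oxygen donors in both ring openings places the vinyl group inward in 21, as the 6π closure requires.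

Step 13
Reactants: 23 5-(ArF-oxy)-2,3-dimethoxy-4-(ArH-oxy)phenol
Product: 24 5-(benzyloxy)-1,2-dimethoxy-3-[3,4,5-trimethoxy-2-(3,4,5-trimethoxyphenoxy)phenoxy]benzene
Conditions: MeI, K2CO3, DMF, rt
Reagents that add atoms: iodomethane, CI
Why: Williamson methylation caps the only free hydroxyl (C3 of ring G), so that the phenol released next is the sole nucleophilic oxygen.

Step 14
Reactants: 24 5-(benzyloxy)-1,2-dimethoxy-3-[3,4,5-trimethoxy-2-(3,4,5-trimethoxyphenoxy)phenoxy]benzene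
Product: 25 3,4-dimethoxy-5-[3,4,5-trimethoxy-2-(3,4,5-trimethoxyphenoxy)phenoxy]phenol
Conditions: H2 (1 atm), Pd/C (10 wt%), EtOAc–MeOH, rt
Reagents that add atoms: none
Why: Catalytic hydrogenolysis cleaves only the benzylic C–O bond, since diaryl and methyl aryl ethers are stable to H2 over Pd/C.

Step 15
Reactants: 25 3,4-dimethoxy-5-[3,4,5-trimethoxy-2-(3,4,5-trimethoxyphenoxy)phenoxy]phenol (ArFGH–OH); 14 trichloroethylene
Product: 26 5-{[(E)-1,2-dichloroethenyl]oxy}-1,2-dimethoxy-3-[3,4,5-trimethoxy-2-(3,4,5-trimethoxyphenoxy)phenoxy]benzene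
Conditions: trichloroethylene (2 equiv), K2CO3 (3 equiv), DMF, 70 °C, N2
Reagents that add atoms: none
Why: As in step 10, anti addition of the unhindered ring F phenoxide to dichloroacetylene generated and consumed in the flask should give the (E)-dichlorovinyl ether and so fixes the future ring E to ring F oxygen without any aryl halide.

Step 16
Reactants: 26 (E)-dichlorovinyl ether of ArFGH–OH
Product: 29 5-(ethynyloxy)-1,2-dimethoxy-3-[3,4,5-trimethoxy-2-(3,4,5-trimethoxyphenoxy)phenoxy]benzene, via chloroethynyl ether 27 (not isolated), via lithium acetylide 28 (not isolated)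
Conditions: n-BuLi (2.5 equiv), THF, −78 to −40 °C; then H2O, −78 °C
Reagents that add atoms: none
Why: The elimination, lithium–chlorine exchange and protonation sequence of step 11 should apply unchanged, because methyl ether-directed lithiation is slow at −78 °C.

**AB ynol ether**

Step 17
Reactants: 30 2,4,6-trimethoxyphenol; 31 4-bromo-2,6-dimethoxybenzaldehyde
Product: 32 2,6-dimethoxy-4-(2,4,6-trimethoxyphenoxy)benzaldehyde
Conditions: CuI (10 mol %), picolinic acid (20 mol %), K3PO4 (2 equiv), DMSO, 90 °C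
Reagents that add atoms: none
Why: Ullmann-type copper-catalysed diaryl ether synthesis with a picolinate ligand tolerates the 2,6-disubstituted phenol, and the para formyl group activates the unhindered bromide and later becomes the C4 oxygen of ring B.

Step 18
Reactants: 32 2,6-dimethoxy-4-(2,4,6-trimethoxyphenoxy)benzaldehyde
Product: 34 2,6-dimethoxy-4-(2,4,6-trimethoxyphenoxy)phenol, via aryl formate 33 (not isolated)
Conditions: mCPBA (1.1 equiv), CH2Cl2, 0 °C to rt; aq. Na2SO3/NaHCO3 wash; then K2CO3 (cat.), MeOH, rt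
Reagents that add atoms: meta-chloroperbenzoic acid, OOC(=O)c1cccc(Cl)c1
Why: Baeyer–Villiger oxidation of the 2,4,6-trioxygenated benzaldehyde with aryl migration, then methanolysis of the formate, should give the hindered ring B phenol.

Step 19
Reactants: 34 2,6-dimethoxy-4-(2,4,6-trimethoxyphenoxy)phenol (ArAB–OH); 14 trichloroethylene
Product: 35 2-{[(E)-1,2-dichloroethenyl]oxy}-1,3-dimethoxy-5-(2,4,6-trimethoxyphenoxy)benzene
Conditions: trichloroethylene (3 equiv), K2CO3 (3 equiv), DMF, 70 °C, N2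
Reagents that add atoms: none
Why: Anti addition of the phenoxide to the linear, unhindered dichloroacetylene generated and consumed in the flask is insensitive to the two ortho methoxy groups, so the hindered oxygen is vinylated where an aryl coupling would be difficult.

Step 20
Reactants: 35 (E)-dichlorovinyl ether of ArAB–OH
Product: 38 2-(ethynyloxy)-1,3-dimethoxy-5-(2,4,6-trimethoxyphenoxy)benzene, via chloroethynyl ether 36 (not isolated), via lithium acetylide 37 (not isolated)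
Conditions: n-BuLi (2.5 equiv), THF, −78 to −40 °C; then H2O, −78 °C
Reagents that add atoms: none
Why: The dichlorovinyl ether to ynol ether conversion of step 11 should proceed faster than lithiation of the trimethoxyarene at this temperature.

**Ring D cyclobutenone and ring C**

Step 21
Reactants: 39 4-(benzyloxy)-3,5-dimethoxybenzaldehyde
Product: 41 4-(benzyloxy)-3,5-dimethoxyphenol, via aryl formate 40 (not isolated)
Conditions: mCPBA (1.2 equiv), CH2Cl2, 0 °C to rt; aq. Na2SO3/NaHCO3 wash; then K2CO3 (cat.), MeOH, rt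
Reagents that add atoms: meta-chloroperbenzoic acid, OOC(=O)c1cccc(Cl)c1
Why: Baeyer–Villiger oxidation with aryl migration and formate methanolysis should give the ring D phenol whose free oxygen is the unhindered one and whose hindered oxygen stays benzylated.

Step 22
Reactants: 41 4-(benzyloxy)-3,5-dimethoxyphenol; 3 3-chloro-4-methoxycyclobut-3-ene-1,2-dione
Product: 42 3-[4-(benzyloxy)-3,5-dimethoxyphenoxy]-4-methoxycyclobut-3-ene-1,2-dione
Conditions: i-Pr2NEt (1.1 equiv), CH2Cl2, −78 to 0 °C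
Reagents that add atoms: none
Why: The addition–elimination on the squaryl chloride used in step 3 should give the mixed squarate and sets the future ring C to ring D ether bond.

Step 23
Reactants: 42 3-[4-(benzyloxy)-3,5-dimethoxyphenoxy]-4-methoxycyclobut-3-ene-1,2-dione
Product: 43 racemic 2-[4-(benzyloxy)-3,5-dimethoxyphenoxy]-4-hydroxy-3-methoxycyclobut-2-en-1-one
Conditions: LiAlH(OtBu)3 (1.05 equiv), THF, −78 °C; then H2O
Reagents that add atoms: none
Why: As in step 4, hydride should add to the carbonyl beside the methoxy-bearing carbon (vinylogous ester of the weaker donor, less hindered), giving a racemic carbinol centre that is lost in step 25.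

Step 24
Reactants: 43 racemic 2-[4-(benzyloxy)-3,5-dimethoxyphenoxy]-4-hydroxy-3-methoxycyclobut-2-en-1-one
Product: 44 racemic 2-[4-(benzyloxy)-3,5-dimethoxyphenoxy]-3,4-dimethoxycyclobut-2-en-1-one
Conditions: MeI (10 equiv), Ag2O (2 equiv), CaSO4, MeCN, rt, dark
Reagents that add atoms: iodomethane, CI
Why: Purdie methylation under base-free conditions should cap the carbinol as in step 5 without touching the racemic centre.

Step 25
Reactants: 44 racemic 2-(ArD-oxy)-3,4-dimethoxycyclobut-2-en-1-one; 38 2-(ethynyloxy)-1,3-dimethoxy-5-(2,4,6-trimethoxyphenoxy)benzene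
Product: 49 5-(ArAB-oxy)-4-(ArD-oxy)-2,3-dimethoxyphenol, via vinylketene 45 (not isolated), via vinylcyclobutenone 46 (not isolated), via dienylketene 47 (not isolated), via cyclohexadienone 48 (not isolated)
Conditions: 44 (1.5 equiv), 38 (1.0 equiv), toluene (0.2 M), argon, 80 °C then 110 °C; then KOH, MeOH, rt
Reagents that add atoms: none
Why: The cyclobutenone–ynol ether benzannulation of step 12 (4π opening, [2+2] cycloaddition, 4π opening, 6π closure, enolisation) should close ring C, the alkyne polarisation again placing the ring B oxygen on C1 beside the ring D oxygen on C6 and the new hydroxyl on C3.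

Step 26
Reactants: 49 5-(ArAB-oxy)-4-(ArD-oxy)-2,3-dimethoxyphenol
Product: 50 1-(ArAB-oxy)-2-(ArD-oxy)-3,4,5-trimethoxybenzene
Conditions: MeI, K2CO3, DMF, rt
Reagents that add atoms: iodomethane, CI
Why: Williamson methylation caps the ring C hydroxyl so that the ring D phenol freed in the next step is the only one.

Step 27
Reactants: 50 1-(ArAB-oxy)-2-(ArD-oxy)-3,4,5-trimethoxybenzene
Product: 51 4-[6-(ArAB-oxy)-2,3,4-trimethoxyphenoxy]-2,6-dimethoxyphenol (ArABCD–OH)
Conditions: H2 (1 atm), Pd/C (10 wt%), EtOAc–MeOH, rt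
Reagents that add atoms: none
Why: Hydrogenolysis of the single benzyl ether should release the hindered C4 hydroxyl of ring D and leave every aryl ether intact.

**ABCD cyclobutenone, union and deprotection**

Step 28
Reactants: 51 ArABCD–OH; 3 3-chloro-4-methoxycyclobut-3-ene-1,2-dione
Product: 52 3-methoxy-4-(ArABCD-oxy)cyclobut-3-ene-1,2-dione
Conditions: i-Pr2NEt (1.2 equiv), CH2Cl2, 0 °C to rt
Reagents that add atoms: none
Why: The 2,6-dimethoxyphenol oxygen attacks the exposed chlorine-bearing carbon of the planar four-membered ring by addition–elimination, so the ether that becomes the tetra-ortho-substituted ring D to ring E link is made without an aryl coupling.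

Step 29
Reactants: 52 3-methoxy-4-(ArABCD-oxy)cyclobut-3-ene-1,2-dione
Product: 53 racemic 4-hydroxy-3-methoxy-2-(ArABCD-oxy)cyclobut-2-en-1-one
Conditions: LiAlH(OtBu)3 (1.05 equiv), THF, −78 °C; then H2O
Reagents that add atoms: none
Why: As in step 4, the bulky hydride should add to the carbonyl beside the methoxy-bearing carbon, here also steered away from the other carbonyl by the ortho-disubstituted aryloxy group; the racemic centre is lost in step 31.

Step 30
Reactants: 53 racemic 4-hydroxy-3-methoxy-2-(ArABCD-oxy)cyclobut-2-en-1-one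
Product: 54 racemic 3,4-dimethoxy-2-(ArABCD-oxy)cyclobut-2-en-1-one
Conditions: MeI (10 equiv), Ag2O (2 equiv), CaSO4, MeCN, rt, dark
Reagents that add atoms: iodomethane, CI
Why: Base-free Purdie methylation should cap the carbinol as in steps 5 and 24.

Step 31
Reactants: 54 racemic 3,4-dimethoxy-2-(ArABCD-oxy)cyclobut-2-en-1-one; 29 5-(ethynyloxy)-1,2-dimethoxy-3-[3,4,5-trimethoxy-2-(3,4,5-trimethoxyphenoxy)phenoxy]benzene
Product: 59 5-(ArFGH-oxy)-4-(ArABCD-oxy)-2,3-dimethoxyphenol, via vinylketene 55 (not isolated), via vinylcyclobutenone 56 (not isolated), via dienylketene 57 (not isolated), via cyclohexadienone 58 (not isolated)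
Conditions: 54 (1.2 equiv), 29 (1.0 equiv), toluene (0.2 M), argon, 80 °C then 110 °C; then KOH, MeOH, rt
Reagents that add atoms: none
Why: The benzannulation of steps 12 and 25 should join the two halves and close ring E with the ring D oxygen on C1, the ring F oxygen on C2, hydrogen on C3 and a free hydroxyl on C4, which needs no protection because the next step exposes every hydroxyl.

Step 32
Reactants: 59 5-(ArFGH-oxy)-4-(ArABCD-oxy)-2,3-dimethoxyphenol
Product: 60 CNP0309601.0 (target)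
Conditions: BBr3 (40 equiv), CH2Cl2, −78 °C to rt, argon; then H2O, 0 °C; Sephadex LH-20 (degassed MeOH)
Reagents that add atoms: none
Why: BBr3 cleaves all twenty aryl methyl ethers by Lewis acid-assisted bromide attack on the methyl groups while diaryl ether bonds are inert, and hydrolysis of the aryl borates should give the target, which has no stereocentre.

## Compound list

1 | dimethyl squarate | COC1=C(OC)C(=O)C1=O | starting material
2 | 3-hydroxy-4-methoxycyclobut-3-ene-1,2-dione | COC1=C(O)C(=O)C1=O | intermediate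
3 | 3-chloro-4-methoxycyclobut-3-ene-1,2-dione (methyl squaryl chloride) | COC1=C(Cl)C(=O)C1=O | intermediate
4 | 3,4,5-trimethoxyphenol | COc1cc(O)cc(OC)c1OC | starting material
5 | 3-methoxy-4-(3,4,5-trimethoxyphenoxy)cyclobut-3-ene-1,2-dione | COC1=C(Oc2cc(OC)c(OC)c(OC)c2)C(=O)C1=O | intermediate
6 | racemic 4-hydroxy-3-methoxy-2-(3,4,5-trimethoxyphenoxy)cyclobut-2-en-1-one | O=C1C(Oc2cc(OC)c(OC)c(OC)c2)=C(OC)C1O | intermediate
7 | racemic 3,4-dimethoxy-2-(3,4,5-trimethoxyphenoxy)cyclobut-2-en-1-one | O=C1C(Oc2cc(OC)c(OC)c(OC)c2)=C(OC)C1OC | intermediate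
8 | 3-hydroxy-4,5-dimethoxybenzaldehyde | COc1cc(C=O)cc(O)c1OC | starting material
9 | 3,4-dimethoxy-5-(methoxymethoxy)benzaldehyde | COCOc1cc(C=O)cc(OC)c1OC | intermediate
10 | 3,4-dimethoxy-5-(methoxymethoxy)phenyl formate | COCOc1cc(OC=O)cc(OC)c1OC | intermediate (not isolated)
11 | 3,4-dimethoxy-5-(methoxymethoxy)phenol | COCOc1cc(O)cc(OC)c1OC | intermediate
12 | 5-(benzyloxy)-1,2-dimethoxy-3-(methoxymethoxy)benzene | COCOc1cc(OCc2ccccc2)cc(OC)c1OC | intermediate
13 | 5-(benzyloxy)-2,3-dimethoxyphenol | Oc1cc(OCc2ccccc2)cc(OC)c1OC | intermediate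
14 | trichloroethylene | ClC=C(Cl)Cl | starting material
15 | 5-(benzyloxy)-1-{[(E)-1,2-dichloroethenyl]oxy}-2,3-dimethoxybenzene | Cl/C=C(Cl)\Oc1cc(OCc2ccccc2)cc(OC)c1OC | intermediate
16 | 5-(benzyloxy)-1-[(chloroethynyl)oxy]-2,3-dimethoxybenzene | ClC#COc1cc(OCc2ccccc2)cc(OC)c1OC | intermediate (not isolated)
17 | lithium 2-[5-(benzyloxy)-2,3-dimethoxyphenoxy]ethynide | [Li]C#COc1cc(OCc2ccccc2)cc(OC)c1OC | intermediate (not isolated)
18 | 1-(benzyloxy)-3-(ethynyloxy)-4,5-dimethoxybenzene | C#COc1cc(OCc2ccccc2)cc(OC)c1OC | intermediate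
19 | (Z)-3,4-dimethoxy-2-(3,4,5-trimethoxyphenoxy)buta-1,3-dien-1-one (vinylketene) | O=C=C(Oc1cc(OC)c(OC)c(OC)c1)/C(OC)=C/OC | intermediate (not isolated)
20 | racemic 3-(ArF-oxy)-4-[(Z)-1,2-dimethoxyethenyl]-4-(ArH-oxy)cyclobut-2-en-1-one | O=C1C=C(Oc2cc(OCc3ccccc3)cc(OC)c2OC)C1(Oc2cc(OC)c(OC)c(OC)c2)/C(OC)=C/OC | intermediate (not isolated)
21 | (3Z,5Z)-3-(ArF-oxy)-5,6-dimethoxy-4-(ArH-oxy)hexa-1,3,5-trien-1-one (dienylketene) | O=C=C/C(Oc1cc(OCc2ccccc2)cc(OC)c1OC)=C(Oc1cc(OC)c(OC)c(OC)c1)\C(OC)=C\OC | intermediate (not isolated)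
22 | racemic 3-(ArF-oxy)-5,6-dimethoxy-4-(ArH-oxy)cyclohexa-2,4-dien-1-one | O=C1C=C(Oc2cc(OCc3ccccc3)cc(OC)c2OC)C(Oc2cc(OC)c(OC)c(OC)c2)=C(OC)C1OC | intermediate (not isolated)
23 | 5-[5-(benzyloxy)-2,3-dimethoxyphenoxy]-2,3-dimethoxy-4-(3,4,5-trimethoxyphenoxy)phenol | Oc1cc(Oc2cc(OCc3ccccc3)cc(OC)c2OC)c(Oc2cc(OC)c(OC)c(OC)c2)c(OC)c1OC | intermediate
24 | 5-(benzyloxy)-1,2-dimethoxy-3-[3,4,5-trimethoxy-2-(3,4,5-trimethoxyphenoxy)phenoxy]benzene | COc1cc(Oc2cc(OCc3ccccc3)cc(OC)c2OC)c(Oc2cc(OC)c(OC)c(OC)c2)c(OC)c1OC | intermediate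
25 | 3,4-dimethoxy-5-[3,4,5-trimethoxy-2-(3,4,5-trimethoxyphenoxy)phenoxy]phenol (ArFGH–OH) | COc1cc(Oc2cc(O)cc(OC)c2OC)c(Oc2cc(OC)c(OC)c(OC)c2)c(OC)c1OC | intermediate
26 | 5-{[(E)-1,2-dichloroethenyl]oxy}-1,2-dimethoxy-3-[3,4,5-trimethoxy-2-(3,4,5-trimethoxyphenoxy)phenoxy]benzene | Cl/C=C(Cl)\Oc1cc(OC)c(OC)c(Oc2cc(OC)c(OC)c(OC)c2Oc2cc(OC)c(OC)c(OC)c2)c1 | intermediate
27 | 5-[(chloroethynyl)oxy]-1,2-dimethoxy-3-[3,4,5-trimethoxy-2-(3,4,5-trimethoxyphenoxy)phenoxy]benzene | ClC#COc1cc(OC)c(OC)c(Oc2cc(OC)c(OC)c(OC)c2Oc2cc(OC)c(OC)c(OC)c2)c1 | intermediate (not isolated)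
28 | lithium 2-(ArFGH-oxy)ethynide | [Li]C#COc1cc(OC)c(OC)c(Oc2cc(OC)c(OC)c(OC)c2Oc2cc(OC)c(OC)c(OC)c2)c1 | intermediate (not isolated)
29 | 5-(ethynyloxy)-1,2-dimethoxy-3-[3,4,5-trimethoxy-2-(3,4,5-trimethoxyphenoxy)phenoxy]benzene | C#COc1cc(OC)c(OC)c(Oc2cc(OC)c(OC)c(OC)c2Oc2cc(OC)c(OC)c(OC)c2)c1 | intermediate
30 | 2,4,6-trimethoxyphenol | COc1cc(OC)c(O)c(OC)c1 | starting material
31 | 4-bromo-2,6-dimethoxybenzaldehyde | COc1cc(Br)cc(OC)c1C=O | starting material
32 | 2,6-dimethoxy-4-(2,4,6-trimethoxyphenoxy)benzaldehyde | COc1cc(OC)c(Oc2cc(OC)c(C=O)c(OC)c2)c(OC)c1 | intermediate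
33 | 2,6-dimethoxy-4-(2,4,6-trimethoxyphenoxy)phenyl formate | COc1cc(OC)c(Oc2cc(OC)c(OC=O)c(OC)c2)c(OC)c1 | intermediate (not isolated)
34 | 2,6-dimethoxy-4-(2,4,6-trimethoxyphenoxy)phenol (ArAB–OH) | COc1cc(OC)c(Oc2cc(OC)c(O)c(OC)c2)c(OC)c1 | intermediate
35 | 2-{[(E)-1,2-dichloroethenyl]oxy}-1,3-dimethoxy-5-(2,4,6-trimethoxyphenoxy)benzene | Cl/C=C(Cl)\Oc1c(OC)cc(Oc2c(OC)cc(OC)cc2OC)cc1OC | intermediate
36 | 2-[(chloroethynyl)oxy]-1,3-dimethoxy-5-(2,4,6-trimethoxyphenoxy)benzene | ClC#COc1c(OC)cc(Oc2c(OC)cc(OC)cc2OC)cc1OC | intermediate (not isolated)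
37 | lithium 2-(ArAB-oxy)ethynide | [Li]C#COc1c(OC)cc(Oc2c(OC)cc(OC)cc2OC)cc1OC | intermediate (not isolated)
38 | 2-(ethynyloxy)-1,3-dimethoxy-5-(2,4,6-trimethoxyphenoxy)benzene | C#COc1c(OC)cc(Oc2c(OC)cc(OC)cc2OC)cc1OC | intermediate
39 | 4-(benzyloxy)-3,5-dimethoxybenzaldehyde | COc1cc(C=O)cc(OC)c1OCc1ccccc1 | starting material
40 | 4-(benzyloxy)-3,5-dimethoxyphenyl formate | COc1cc(OC=O)cc(OC)c1OCc1ccccc1 | intermediate (not isolated)
41 | 4-(benzyloxy)-3,5-dimethoxyphenol | COc1cc(O)cc(OC)c1OCc1ccccc1 | intermediate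
42 | 3-[4-(benzyloxy)-3,5-dimethoxyphenoxy]-4-methoxycyclobut-3-ene-1,2-dione | COC1=C(Oc2cc(OC)c(OCc3ccccc3)c(OC)c2)C(=O)C1=O | intermediate
43 | racemic 2-[4-(benzyloxy)-3,5-dimethoxyphenoxy]-4-hydroxy-3-methoxycyclobut-2-en-1-one | O=C1C(Oc2cc(OC)c(OCc3ccccc3)c(OC)c2)=C(OC)C1O | intermediate
44 | racemic 2-[4-(benzyloxy)-3,5-dimethoxyphenoxy]-3,4-dimethoxycyclobut-2-en-1-one | O=C1C(Oc2cc(OC)c(OCc3ccccc3)c(OC)c2)=C(OC)C1OC | intermediate
45 | (Z)-2-(ArD-oxy)-3,4-dimethoxybuta-1,3-dien-1-one (vinylketene) | O=C=C(Oc1cc(OC)c(OCc2ccccc2)c(OC)c1)/C(OC)=C/OC | intermediate (not isolated)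
46 | racemic 3-(ArAB-oxy)-4-(ArD-oxy)-4-[(Z)-1,2-dimethoxyethenyl]cyclobut-2-en-1-one | O=C1C=C(Oc2c(OC)cc(Oc3c(OC)cc(OC)cc3OC)cc2OC)C1(Oc2cc(OC)c(OCc3ccccc3)c(OC)c2)/C(OC)=C/OC | intermediate (not isolated)
47 | (3Z,5Z)-3-(ArAB-oxy)-4-(ArD-oxy)-5,6-dimethoxyhexa-1,3,5-trien-1-one (dienylketene) | O=C=C/C(Oc1c(OC)cc(Oc2c(OC)cc(OC)cc2OC)cc1OC)=C(Oc1cc(OC)c(OCc2ccccc2)c(OC)c1)\C(OC)=C\OC | intermediate (not isolated)
48 | racemic 3-(ArAB-oxy)-4-(ArD-oxy)-5,6-dimethoxycyclohexa-2,4-dien-1-one | O=C1C=C(Oc2c(OC)cc(Oc3c(OC)cc(OC)cc3OC)cc2OC)C(Oc2cc(OC)c(OCc3ccccc3)c(OC)c2)=C(OC)C1OC | intermediate (not isolated)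
49 | 5-(ArAB-oxy)-4-(ArD-oxy)-2,3-dimethoxyphenol | Oc1cc(Oc2c(OC)cc(Oc3c(OC)cc(OC)cc3OC)cc2OC)c(Oc2cc(OC)c(OCc3ccccc3)c(OC)c2)c(OC)c1OC | intermediate
50 | 1-(ArAB-oxy)-2-(ArD-oxy)-3,4,5-trimethoxybenzene | COc1cc(Oc2c(OC)cc(Oc3c(OC)cc(OC)cc3OC)cc2OC)c(Oc2cc(OC)c(OCc3ccccc3)c(OC)c2)c(OC)c1OC | intermediate
51 | 4-[6-(ArAB-oxy)-2,3,4-trimethoxyphenoxy]-2,6-dimethoxyphenol (ArABCD–OH) | COc1cc(Oc2c(OC)cc(Oc3c(OC)cc(OC)cc3OC)cc2OC)c(Oc2cc(OC)c(O)c(OC)c2)c(OC)c1OC | intermediate
52 | 3-methoxy-4-(ArABCD-oxy)cyclobut-3-ene-1,2-dione | COC1=C(Oc2c(OC)cc(Oc3c(Oc4c(OC)cc(Oc5c(OC)cc(OC)cc5OC)cc4OC)cc(OC)c(OC)c3OC)cc2OC)C(=O)C1=O | intermediate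
53 | racemic 4-hydroxy-3-methoxy-2-(ArABCD-oxy)cyclobut-2-en-1-one | O=C1C(Oc2c(OC)cc(Oc3c(Oc4c(OC)cc(Oc5c(OC)cc(OC)cc5OC)cc4OC)cc(OC)c(OC)c3OC)cc2OC)=C(OC)C1O | intermediate
54 | racemic 3,4-dimethoxy-2-(ArABCD-oxy)cyclobut-2-en-1-one | O=C1C(Oc2c(OC)cc(Oc3c(Oc4c(OC)cc(Oc5c(OC)cc(OC)cc5OC)cc4OC)cc(OC)c(OC)c3OC)cc2OC)=C(OC)C1OC | intermediate
55 | (Z)-3,4-dimethoxy-2-(ArABCD-oxy)buta-1,3-dien-1-one (vinylketene) | O=C=C(Oc1c(OC)cc(Oc2c(Oc3c(OC)cc(Oc4c(OC)cc(OC)cc4OC)cc3OC)cc(OC)c(OC)c2OC)cc1OC)/C(OC)=C/OC | intermediate (not isolated)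
56 | racemic 3-(ArFGH-oxy)-4-(ArABCD-oxy)-4-[(Z)-1,2-dimethoxyethenyl]cyclobut-2-en-1-one | O=C1C=C(Oc2cc(OC)c(OC)c(Oc3cc(OC)c(OC)c(OC)c3Oc3cc(OC)c(OC)c(OC)c3)c2)C1(Oc2c(OC)cc(Oc3c(Oc4c(OC)cc(Oc5c(OC)cc(OC)cc5OC)cc4OC)cc(OC)c(OC)c3OC)cc2OC)/C(OC)=C/OC | intermediate (not isolated)
57 | (3Z,5Z)-3-(ArFGH-oxy)-4-(ArABCD-oxy)-5,6-dimethoxyhexa-1,3,5-trien-1-one (dienylketene) | O=C=C/C(Oc1cc(OC)c(OC)c(Oc2cc(OC)c(OC)c(OC)c2Oc2cc(OC)c(OC)c(OC)c2)c1)=C(Oc1c(OC)cc(Oc2c(Oc3c(OC)cc(Oc4c(OC)cc(OC)cc4OC)cc3OC)cc(OC)c(OC)c2OC)cc1OC)\C(OC)=C\OC | intermediate (not isolated)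
58 | racemic 3-(ArFGH-oxy)-4-(ArABCD-oxy)-5,6-dimethoxycyclohexa-2,4-dien-1-one | O=C1C=C(Oc2cc(OC)c(OC)c(Oc3cc(OC)c(OC)c(OC)c3Oc3cc(OC)c(OC)c(OC)c3)c2)C(Oc2c(OC)cc(Oc3c(Oc4c(OC)cc(Oc5c(OC)cc(OC)cc5OC)cc4OC)cc(OC)c(OC)c3OC)cc2OC)=C(OC)C1OC | intermediate (not isolated)
59 | 5-(ArFGH-oxy)-4-(ArABCD-oxy)-2,3-dimethoxyphenol (octamer, free OH on C4 of ring E) | Oc1cc(Oc2cc(OC)c(OC)c(Oc3cc(OC)c(OC)c(OC)c3Oc3cc(OC)c(OC)c(OC)c3)c2)c(Oc2c(OC)cc(Oc3c(Oc4c(OC)cc(Oc5c(OC)cc(OC)cc5OC)cc4OC)cc(OC)c(OC)c3OC)cc2OC)c(OC)c1OC | intermediate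
60 | CNP0309601.0 | Oc1cc(O)c(Oc2cc(O)c(Oc3cc(O)c(O)c(O)c3Oc3cc(O)c(Oc4c(Oc5cc(O)c(O)c(Oc6cc(O)c(O)c(O)c6Oc6cc(O)c(O)c(O)c6)c5)cc(O)c(O)c4O)c(O)c3)c(O)c2)c(O)c1 | target

## Step count and risk

Total step count: 32. Longest linear sequence: 13 steps (steps 6–16, 31 and 32, from aldehyde 8; the chain 1, 2, 22–32 from dimethyl squarate is equally long).

**Step 12 (key benzannulation).** The vinylketene may dimerise or acylate the product phenol faster than it adds the ynol ether, or the cycloaddition may proceed with the reverse regiochemistry. The fallback sets out from 4 and returns at 25, bypassing steps 13 and 14, and uses only Ullmann etherification and Baeyer–Villiger chemistry. Phenol 4 is coupled with commercial 2-bromo-3,4,5-trimethoxybenzaldehyde (CuI, picolinic acid, K3PO4, DMSO, 100 °C; the ortho formyl group activates the bromide) to give 3,4,5-trimethoxy-2-(3,4,5-trimethoxyphenoxy)benzaldehyde F1. mCPBA converts it into 3,4,5-trimethoxy-2-(3,4,5-trimethoxyphenoxy)phenyl formate F2, and K2CO3 in MeOH gives 3,4,5-trimethoxy-2-(3,4,5-trimethoxyphenoxy)phenol F3. A second copper-catalysed coupling of F3 with commercial 3-bromo-4,5-dimethoxybenzaldehyde gives 3,4-dimethoxy-5-[3,4,5-trimethoxy-2-(3,4,5-trimethoxyphenoxy)phenoxy]benzaldehyde F4. mCPBA then gives 3,4-dimethoxy-5-[3,4,5-trimethoxy-2-(3,4,5-trimethoxyphenoxy)phenoxy]phenyl formate F5, whose methanolysis gives 25.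

**Step 31 (union of the two halves).** Capture of a bulky vinylketene by a bulky ynol ether at near-equimolar ratio may be slower than decomposition of the ketene. The fallback sets out from 51 and 25 and returns at 60; it builds ring E from a preformed arene and joins the halves by cross-coupling. Phenol 51 is coupled with 2-bromo-3,4,5-trimethoxybenzaldehyde (CuI, picolinic acid, K3PO4, DMSO, 110 °C) to give 3,4,5-trimethoxy-2-(ArABCD-oxy)benzaldehyde F6. mCPBA gives 3,4,5-trimethoxy-2-(ArABCD-oxy)phenyl formate F7, and methanolysis gives 3,4,5-trimethoxy-2-(ArABCD-oxy)phenol F8. Phenol 25 is converted with Tf2O and pyridine into ArFGH trifluoromethanesulfonate F9. F8 and F9 are joined by palladium-catalysed diaryl ether formation (Pd(OAc)2, t-BuXPhos, K3PO4, toluene, 100 °C) to give 1-(ArFGH-oxy)-2-(ArABCD-oxy)-3,4,5-trimethoxybenzene F10, which BBr3 in CH2Cl2 demethylates to 60.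

**Step 4 (regioselective hydride addition; first of three such reductions).** Hydride may be delivered to the wrong carbonyl, or the aryloxy group may be lost by conjugate addition–elimination. The fallback sets out from 4 and returns at 7; it removes the regiochemical question by reducing a symmetrical squarate. Two equivalents of 4 and commercial 3,4-dichlorocyclobut-3-ene-1,2-dione (i-Pr2NEt, CH2Cl2, −78 to 0 °C) give 3,4-bis(3,4,5-trimethoxyphenoxy)cyclobut-3-ene-1,2-dione F11. LiAlH(OtBu)3 reduces either carbonyl to give racemic 4-hydroxy-2,3-bis(3,4,5-trimethoxyphenoxy)cyclobut-2-en-1-one F12. MeI and Ag2O give racemic 4-methoxy-2,3-bis(3,4,5-trimethoxyphenoxy)cyclobut-2-en-1-one F13. One equivalent of NaOMe in MeOH–THF (−40 to 0 °C) then replaces only the aryloxy group on C3, the vinylogous ester carbon, by addition–elimination, which gives 7 and returns one equivalent of 4.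

## Further compounds

F1 | step 12 | 3,4,5-trimethoxy-2-(3,4,5-trimethoxyphenoxy)benzaldehyde | COc1cc(C=O)c(Oc2cc(OC)c(OC)c(OC)c2)c(OC)c1OC
F2 | step 12 | 3,4,5-trimethoxy-2-(3,4,5-trimethoxyphenoxy)phenyl formate | COc1cc(OC=O)c(Oc2cc(OC)c(OC)c(OC)c2)c(OC)c1OC
F3 | step 12 | 3,4,5-trimethoxy-2-(3,4,5-trimethoxyphenoxy)phenol | COc1cc(O)c(Oc2cc(OC)c(OC)c(OC)c2)c(OC)c1OC
F4 | step 12 | 3,4-dimethoxy-5-[3,4,5-trimethoxy-2-(3,4,5-trimethoxyphenoxy)phenoxy]benzaldehyde | COc1cc(Oc2cc(C=O)cc(OC)c2OC)c(Oc2cc(OC)c(OC)c(OC)c2)c(OC)c1OC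
F5 | step 12 | 3,4-dimethoxy-5-[3,4,5-trimethoxy-2-(3,4,5-trimethoxyphenoxy)phenoxy]phenyl formate | COc1cc(Oc2cc(OC=O)cc(OC)c2OC)c(Oc2cc(OC)c(OC)c(OC)c2)c(OC)c1OC
F6 | step 31 | 3,4,5-trimethoxy-2-(ArABCD-oxy)benzaldehyde | O=Cc1cc(OC)c(OC)c(OC)c1Oc1c(OC)cc(Oc2c(Oc3c(OC)cc(Oc4c(OC)cc(OC)cc4OC)cc3OC)cc(OC)c(OC)c2OC)cc1OC
F7 | step 31 | 3,4,5-trimethoxy-2-(ArABCD-oxy)phenyl formate | O=COc1cc(OC)c(OC)c(OC)c1Oc1c(OC)cc(Oc2c(Oc3c(OC)cc(Oc4c(OC)cc(OC)cc4OC)cc3OC)cc(OC)c(OC)c2OC)cc1OC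
F8 | step 31 | 3,4,5-trimethoxy-2-(ArABCD-oxy)phenol | Oc1cc(OC)c(OC)c(OC)c1Oc1c(OC)cc(Oc2c(Oc3c(OC)cc(Oc4c(OC)cc(OC)cc4OC)cc3OC)cc(OC)c(OC)c2OC)cc1OC
F9 | step 31 | ArFGH trifluoromethanesulfonate | O=S(=O)(Oc1cc(OC)c(OC)c(Oc2cc(OC)c(OC)c(OC)c2Oc2cc(OC)c(OC)c(OC)c2)c1)C(F)(F)F
F10 | step 31 | 1-(ArFGH-oxy)-2-(ArABCD-oxy)-3,4,5-trimethoxybenzene | COc1cc(Oc2cc(OC)c(OC)c(Oc3cc(OC)c(OC)c(OC)c3Oc3cc(OC)c(OC)c(OC)c3)c2)c(Oc2c(OC)cc(Oc3c(Oc4c(OC)cc(Oc5c(OC)cc(OC)cc5OC)cc4OC)cc(OC)c(OC)c3OC)cc2OC)c(OC)c1OC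
F11 | step 4 | 3,4-bis(3,4,5-trimethoxyphenoxy)cyclobut-3-ene-1,2-dione | O=C1C(=O)C(Oc2cc(OC)c(OC)c(OC)c2)=C1Oc1cc(OC)c(OC)c(OC)c1
F12 | step 4 | racemic 4-hydroxy-2,3-bis(3,4,5-trimethoxyphenoxy)cyclobut-2-en-1-one | O=C1C(Oc2cc(OC)c(OC)c(OC)c2)=C(Oc2cc(OC)c(OC)c(OC)c2)C1O
F13 | step 4 | racemic 4-methoxy-2,3-bis(3,4,5-trimethoxyphenoxy)cyclobut-2-en-1-one | O=C1C(Oc2cc(OC)c(OC)c(OC)c2)=C(Oc2cc(OC)c(OC)c(OC)c2)C1OC
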